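**Retrosynthetic overview**
- Target ⇐ 7-O-silyl 8,9-cis-diol (late bis-angeloylation) ⇐ cis-dihydroxylation of a C8=C9 cycloheptene anti to O7; the C3 methyl comes from cuprate addition to a C2=C3 enone.
- Key disconnection: the cyclobutane and six-membered enone ring ⇐ 1,2-shift of C10 from C1 to C11 (semipinacol ring contraction) in a bridgehead-siloxy endo-bromonorbornene.
- That norbornene and the seven-membered ring ⇐ intramolecular Diels–Alder reaction of a 1-siloxy-5,5-disubstituted cyclopentadiene with a tethered (E)-bromoalkene.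
- Diene precursor ⇐ Michael adduct of 2-methylcyclopentane-1,3-dione and a bromodienone (from 3-chloro-3-methylbutyne and acrolein), desymmetrised by asymmetric transfer hydrogenation (sets C10).
- Ring order: cyclopentane (bought) → norbornene plus seven-membered ring (one step) → cyclobutane and cyclohexenone by the 1,2-shift.

Assumption: the target is 8,9-di-O-angeloyl-7-hydroxylongipinan-1-one; angelic acid and 3-chloro-3-methylbut-1-yne are taken as commercial.

Atom labels (longipinane numbering, used for all tricyclic compounds): C1 ketone carbon, C2, C3 (bears methyl C15), C4, C5, C6 (gem-dimethyl), C7 (OH), C8 and C9 (O-angeloyl), C10 (quaternary, methyl C14), C11. The cyclobutane is C4–C5–C11–C10. In compounds 12–15 C10 is bonded to C1 instead of C11.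

**Route**

Step 1
Reactants: 1 3-chloro-3-methylbut-1-yne; 2 acrolein
Product: 3 rac-4,4-dimethylhex-1-en-5-yn-3-ol
Conditions: Zn dust, THF, 0 °C to rt; aq NH4Cl
Reagents that add atoms: none
Why: Barbier propargylation: the allenylzinc from 1 adds 1,2 to the aldehyde through its dimethyl-substituted γ-carbon (SE2'), which builds quaternary C6 next to the C7 carbinol (this stereocentre is erased in step 3).

Step 2
Reactants: 3
Product: 5 rac-(E)-6-bromo-4,4-dimethylhexa-1,5-dien-3-ol, via vinylstannane 4 (not isolated)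
Conditions: Bu3SnH, PdCl2(PPh3)2 (2 mol %), THF, 0 °C; then NBS, CH2Cl2, −20 °C; aq KF
Reagents that add atoms: tributyltin hydride CCCC[SnH](CCCC)CCCC (tin into 4 only); N-bromosuccinimide O=C1CCC(=O)N1Br
Why: Palladium-catalysed syn-hydrostannation puts tin on the terminal carbon (the quaternary neighbour blocks the internal one) and bromodestannylation goes with retention, so the bromoalkene is E.

Step 3
Reactants: 5
Product: 6 (E)-6-bromo-4,4-dimethylhexa-1,5-dien-3-one
Conditions: Dess–Martin periodinane, NaHCO3, CH2Cl2, 0 °C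
Reagents that add atoms: none
Why: Dess–Martin oxidation of the allylic alcohol under buffered conditions that spare the bromoalkene and the polymerisable vinyl ketone.

Step 4
Reactants: 6; 7 2-methylcyclopentane-1,3-dione
Product: 8 2-[(E)-6-bromo-4,4-dimethyl-3-oxohex-5-en-1-yl]-2-methylcyclopentane-1,3-dione
Conditions: Et3N (10 mol %), EtOAc, rt
Reagents that add atoms: none
Why: Michael addition of the acidic dione to the vinyl ketone forms the C9–C10 bond; quaternary C6 leaves the chain ketone only one enolisable side, so no Hajos-type aldol cyclisation can follow.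

Step 5
Reactants: 8
Product: 9 (2R,3R)-2-[(E)-6-bromo-4,4-dimethyl-3-oxohex-5-en-1-yl]-3-hydroxy-2-methylcyclopentan-1-one
Conditions: RuCl[(R,R)-TsDPEN](p-cymene) (1 mol %), HCO2H/Et3N (5:2), CH2Cl2, rt
Reagents that add atoms: none
Why: Noyori asymmetric transfer hydrogenation desymmetrises the 2,2-disubstituted dione (hydride anti to the larger C2 substituent), fixing the quaternary carbon (future C10) as R, while the hindered tert-alkyl chain ketone reacts far more slowly; the (R,R) catalyst is assigned by analogy with aryl ketones.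

Step 6
Reactants: 9
Product: 10 (2R)-2-[(E)-6-bromo-4,4-dimethyl-3-oxohex-5-en-1-yl]-2-methylcyclopent-3-en-1-one
Conditions: Martin sulfurane, CH2Cl2, 0 °C to rt
Reagents that add atoms: none
Why: Dehydration of the secondary alcohol, which has β-hydrogens on one side only, gives the cyclopent-3-enone without touching C10; isomerisation into conjugation would be harmless because both enones give the same dienol ether.

Step 7
Reactants: 10
Product: 12 tricyclic endo-bromo bridgehead silyl ether (Diels–Alder adduct), via silyl dienol ether 11 (not isolated)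
Conditions: TBSOTf (1.05 equiv), Et3N, CH2Cl2, −78 to 0 °C; then PhMe, BHT, 110 °C
Reagents that add atoms: tert-butyldimethylsilyl triflate CC(C)(C)[Si](C)(C)OS(=O)(=O)C(F)(F)F
Why: Soft enolisation at the doubly activated ring CH2 gives a 1-siloxy-5,5-disubstituted cyclopentadiene (no 1,5-H shift possible) that undergoes intramolecular Diels–Alder reaction; the tether brings the bromoalkene to the diene face syn to C9 and bonds C5 to the unsubstituted terminus C4, so C6 is exo and, from the E-alkene, Br is endo, and C10 thereby sets C1, C4, C5 and C11.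

Step 8
Reactants: 12
Product: 13 C8=C9 enone of 12
Conditions: IBX, DMSO/PhF (1:2), 70 °C
Reagents that add atoms: none
Why: IBX dehydrogenation of a ketone; C7=O can enolise only toward C8 (C6 is quaternary) and C1 is masked as its silyl ether, so only the cis C8=C9 enone forms.

Step 9
Reactants: 13
Product: 14 (7R)-allylic alcohol
Conditions: (S)-Me-CBS (20 mol %), catecholborane, PhMe, −78 °C
Reagents that add atoms: none
Why: Corey–Bakshi–Shibata 1,2-reduction with quaternary C6 as the large group gives the (7R) alcohol (the target's C7 configuration) by reagent control; catecholborane does not hydroborate the alkenes.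

Step 10
Reactants: 14
Product: 15 7-O-TBS ether of 14
Conditions: TBSOTf, 2,6-lutidine, CH2Cl2, −40 to 0 °C
Reagents that add atoms: tert-butyldimethylsilyl triflate CC(C)(C)[Si](C)(C)OS(=O)(=O)C(F)(F)F
Why: Silylation of the hindered secondary alcohol; the ether later directs the dihydroxylation and keeps O7 free of acyl groups.

Step 11
Reactants: 15
Product: 16 (7R)-7-(tert-butyldimethylsilyloxy)longipina-2,8-dien-1-one
Conditions: AgOTf (1.5 equiv), 2,6-di-tert-butylpyridine, CH2Cl2, −40 to 0 °C; aq NaHCO3
Reagents that add atoms: none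
Why: Proposed new method: silver-triggered silyl-semipinacol ring contraction. The C1–C10 bond is antiperiplanar (about 155°) to the endo C11–Br bond, so as AgOTf abstracts bromide C10 shifts from C1 to C11 with inversion at C11 and retention at C10, the bridgehead siloxy oxygen takes up the charge as a conjugated 1-siloxyallyl cation and triflate removes silicon to give the enone; the cyclopentane C1–C11–C5–C4–C10 thus contracts to the cyclobutane while the other five-membered ring expands to the cyclohexenone. The closest known reaction is the silver-assisted Tiffeneau-type semipinacol rearrangement of halohydrins and their silyl ethers, which has not been shown in this strain-increasing norbornane-to-bicyclo[3.1.1]heptane direction.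

Step 12
Reactants: 16
Product: 17 (3R,7R)-7-(tert-butyldimethylsilyloxy)longipin-8-en-1-one
Conditions: Me2CuLi (from CuI and 2 MeLi), Et2O, −40 °C; aq NH4Cl
Reagents that add atoms: lithium dimethylcuprate [Li+].C[Cu-]C
Why: Cuprate conjugate addition to the bicyclo[3.1.1]heptenone from the face away from the C10 bridge and its C14 methyl (as with apoverbenone) places C15 on the C5 side, giving (3R); the β-neopentyl C8=C9 alkene and the allylic silyl ether are inert.

Step 13
Reactants: 17
Product: 18 7-O-TBS-7,8,9-trihydroxylongipinan-1-one (8,9-cis-diol)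
Conditions: OsO4 (10 mol %), NMO, acetone/H2O (5:1), rt
Reagents that add atoms: osmium tetroxide O=[Os](=O)(=O)=O; N-methylmorpholine N-oxide C[N+]1([O-])CCOCC1; water O
Why: Upjohn cis-dihydroxylation of the only alkene from the face anti to the bulky allylic C7–OTBS group (Kishi's rule) gives the 8,9-cis-diol trans to O7, the target's C8 and C9 configuration.

Step 14
Reactants: 18; 19 angelic acid
Product: 21 7-O-TBS ether of the target, via mixed anhydride 20 (not isolated)
Conditions: 19 (6 equiv), 2,4,6-trichlorobenzoyl chloride, Et3N, PhMe, rt; then 18, PhMe, 80 °C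
Reagents that add atoms: 2,4,6-trichlorobenzoyl chloride O=C(Cl)c1c(Cl)cc(Cl)cc1Cl (into 20 only)
Why: Yamaguchi-type mixed-anhydride acylation without DMAP, the conditions used to put angelate on hindered alcohols without Z-to-E isomerisation, esterifies both hydroxyls with retention at C8 and C9.

Step 15
Reactants: 21
Product: 22 target, 8,9-di-O-angeloyl-7-hydroxylongipinan-1-one
Conditions: HF·pyridine, THF/pyridine, 0 °C to rt
Reagents that add atoms: none
Why: Fluoride desilylation of the secondary silyl ether under buffered conditions that neither cleave nor isomerise the angelates.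

**Compound list**

1 | 3-chloro-3-methylbut-1-yne | CC(C)(Cl)C#C | starting material
2 | acrolein (prop-2-enal) | C=CC=O | starting material
3 | rac-4,4-dimethylhex-1-en-5-yn-3-ol | C=CC(O)C(C)(C)C#C | intermediate
4 | rac-(E)-4,4-dimethyl-6-(tributylstannyl)hexa-1,5-dien-3-ol | C=CC(O)C(C)(C)/C=C/[Sn](CCCC)(CCCC)CCCC | intermediate (not isolated)
5 | rac-(E)-6-bromo-4,4-dimethylhexa-1,5-dien-3-ol | C=CC(O)C(C)(C)/C=C/Br | intermediate
6 | (E)-6-bromo-4,4-dimethylhexa-1,5-dien-3-one | C=CC(=O)C(C)(C)/C=C/Br | intermediate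
7 | 2-methylcyclopentane-1,3-dione | CC1C(=O)CCC1=O | starting material
8 | 2-[(E)-6-bromo-4,4-dimethyl-3-oxohex-5-en-1-yl]-2-methylcyclopentane-1,3-dione | CC1(CCC(=O)C(C)(C)/C=C/Br)C(=O)CCC1=O | intermediate
9 | (2R,3R)-2-[(E)-6-bromo-4,4-dimethyl-3-oxohex-5-en-1-yl]-3-hydroxy-2-methylcyclopentan-1-one (OH cis to the chain) | O=C1CC[C@@H](O)[C@@]1(C)CCC(=O)C(C)(C)/C=C/Br | intermediate
10 | (2R)-2-[(E)-6-bromo-4,4-dimethyl-3-oxohex-5-en-1-yl]-2-methylcyclopent-3-en-1-one | O=C1CC=C[C@@]1(C)CCC(=O)C(C)(C)/C=C/Br | intermediate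
11 | (5R)-1-(tert-butyldimethylsilyloxy)-5-methyl-5-[(E)-6-bromo-4,4-dimethyl-3-oxohex-5-en-1-yl]cyclopenta-1,3-diene | CC(C)(C)[Si](C)(C)OC1=CC=C[C@@]1(C)CCC(=O)C(C)(C)/C=C/Br | intermediate (not isolated)
12 | Diels–Alder adduct: norbornene with bridgehead C1 (OTBS) bonded to C2, C10 and C11; C2=C3; C4 bridgehead H; C11–Br endo; C5 bears C6 exo; bridge C10 (R) bears methyl C14 syn to C2=C3; seven-membered ring C4–C5–C6(CH3)2–C7(=O)–C8H2–C9H2–C10 | CC(C)(C)[Si](C)(C)O[C@@]12C=C[C@H]3[C@@H]([C@H]1Br)C(C)(C)C(=O)CC[C@@]23C | intermediate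
13 | 12 with a cis C8=C9 double bond (7-oxo-8-ene) | CC(C)(C)[Si](C)(C)O[C@@]12C=C[C@H]3[C@@H]([C@H]1Br)C(C)(C)C(=O)/C=C\[C@@]23C | intermediate
14 | (7R)-allylic alcohol from 13 | CC(C)(C)[Si](C)(C)O[C@@]12C=C[C@H]3[C@@H]([C@H]1Br)C(C)(C)[C@H](O)/C=C\[C@@]23C | intermediate
15 | 7-O-TBS ether of 14 | CC(C)(C)[Si](C)(C)O[C@@]12C=C[C@H]3[C@@H]([C@H]1Br)C(C)(C)[C@H](O[Si](C)(C)C(C)(C)C)/C=C\[C@@]23C | intermediate
16 | (7R)-7-(tert-butyldimethylsilyloxy)longipina-2,8-dien-1-one; C4, C5, C10, C11 as in the target | CC1(C)[C@H](O[Si](C)(C)C(C)(C)C)/C=C\[C@@]2(C)[C@@H]3C(=O)C=C[C@H]2[C@H]13 | intermediate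
17 | (3R,7R)-7-(tert-butyldimethylsilyloxy)longipin-8-en-1-one (C15 on the C5 side, anti to C14) | CC1(C)[C@H](O[Si](C)(C)C(C)(C)C)/C=C\[C@@]2(C)[C@@H]3C(=O)C[C@@H](C)[C@H]2[C@H]13 | intermediate
18 | 7-O-TBS-7,8,9-trihydroxylongipinan-1-one; 8,9-cis-diol trans to O7, all centres as in the target | CC1(C)[C@H](O[Si](C)(C)C(C)(C)C)[C@@H](O)[C@@H](O)[C@@]2(C)[C@@H]3C(=O)C[C@@H](C)[C@H]2[C@H]13 | intermediate
19 | angelic acid, (Z)-2-methylbut-2-enoic acid | C/C=C(/C)C(=O)O | starting material
20 | (Z)-2-methylbut-2-enoic 2,4,6-trichlorobenzoic anhydride | C/C=C(/C)C(=O)OC(=O)c1c(Cl)cc(Cl)cc1Cl | intermediate (not isolated)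
21 | 7-O-TBS ether of the target (8,9-bis-angelate) | CC1(C)[C@H](O[Si](C)(C)C(C)(C)C)[C@@H](OC(=O)/C(C)=C\C)[C@@H](OC(=O)/C(C)=C\C)[C@@]2(C)[C@@H]3C(=O)C[C@@H](C)[C@H]2[C@H]13 | intermediate
22 | (3R,4S,5S,7S,8R,9S,10R,11R)-7-hydroxy-1-oxolongipinane-8,9-diyl bis[(Z)-2-methylbut-2-enoate] | C/C=C(/C)C(=O)O[C@@H]1[C@@H](O)C(C)(C)[C@H]2[C@@H]3[C@H](C)CC(=O)[C@H]2[C@]3(C)[C@@H]1OC(=O)/C(C)=C\C | target

**Step count and risks**

Total: 15 steps. Longest linear sequence: 15 steps (from 1 and 2; 7 and 19 are bought).

Steps most likely to fail: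

Step 11 (proposed new ring contraction). The shift runs against ring strain and a secondary endo-norbornyl bromide may ionise sluggishly. The fallback uses the known base- or silver-promoted halohydrin semipinacol rearrangement on the free alcohol: it sets out from 15, where excess TBAF (THF, 50 °C) removes both silyl groups to give the bromohydrin diol F1. In F1 epoxide closure is geometrically impossible, so KH/18-crown-6 (THF, 0 °C to rt) or Ag2O drives the oxyanion-pushed shift of C10 to give the 7-hydroxy dienone F2. Silylation of F2 with TBSOTf/2,6-lutidine comes back to the route at 16.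

Step 14 (double angeloylation of a hindered cis-diol, with a risk of tiglate formation). The fallback builds the Z-olefins on the substrate instead of transferring angelate: it sets out from 18, which is acylated with 2-bromopropanoyl bromide/pyridine to the bis(2-bromopropanoate) F3. A Michaelis–Becker reaction with potassium bis(2,2,2-trifluoroethyl) phosphite gives the bis-phosphonate F4. Double Still–Gennari olefination (KHMDS, 18-crown-6, acetaldehyde, THF, −78 °C) comes back to the route at 21.

Step 5 (chemoselective, enantioselective reduction of one of three ketones; the sense of induction is assigned by analogy). The fallback replaces asymmetric catalysis by resolution: it sets out from 8, which NaBH4 (0.3 equiv, MeOH/CH2Cl2, −78 °C) reduces to the racemic cis-ketol F5, the minor trans isomer being removed by chromatography. Amano lipase PS with vinyl acetate acylates the (3R) alcohol (Kazlauskas rule) to the (2R,3R) acetate F6, which is separated from the unreacted enantiomer. Methanolysis of F6 (K2CO3, MeOH, 0 °C) comes back to the route at 9.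

**Further compounds**

F1 | step 11 | bromohydrin diol: 12-type skeleton with C8=C9, free bridgehead C1–OH, free (7R)-OH and endo C11–Br | O[C@@]12C=C[C@H]3[C@@H]([C@H]1Br)C(C)(C)[C@H](O)/C=C\[C@@]23C
F2 | step 11 | (7R)-7-hydroxylongipina-2,8-dien-1-one | CC1(C)[C@H](O)/C=C\[C@@]2(C)[C@@H]3C(=O)C=C[C@H]2[C@H]13
F3 | step 14 | 8,9-bis(2-bromopropanoate) of 18 (mixture at the bromo-bearing carbons) | CC1(C)[C@H](O[Si](C)(C)C(C)(C)C)[C@@H](OC(=O)C(C)Br)[C@@H](OC(=O)C(C)Br)[C@@]2(C)[C@@H]3C(=O)C[C@@H](C)[C@H]2[C@H]13
F4 | step 14 | 8,9-bis{2-[bis(2,2,2-trifluoroethoxy)phosphoryl]propanoate} of 18 | CC1(C)[C@H](O[Si](C)(C)C(C)(C)C)[C@@H](OC(=O)C(C)P(=O)(OCC(F)(F)F)OCC(F)(F)F)[C@@H](OC(=O)C(C)P(=O)(OCC(F)(F)F)OCC(F)(F)F)[C@@]2(C)[C@@H]3C(=O)C[C@@H](C)[C@H]2[C@H]13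
F5 | step 5 | rac-(2R*,3R*)-2-[(E)-6-bromo-4,4-dimethyl-3-oxohex-5-en-1-yl]-3-hydroxy-2-methylcyclopentan-1-one (racemate, relative configuration shown) | O=C1CC[C@@H](O)[C@@]1(C)CCC(=O)C(C)(C)/C=C/Br
F6 | step 5 | (1R,2R)-2-[(E)-6-bromo-4,4-dimethyl-3-oxohex-5-en-1-yl]-2-methyl-3-oxocyclopentyl acetate | O=C1CC[C@@H](OC(C)=O)[C@@]1(C)CCC(=O)C(C)(C)/C=C/Br
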